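**Assumptions:** (i) MOM is used for all three phenols and is removed last; the aryl OMe is the natural one. (ii) The Z-selective cross-metathesis is run with the ring-B allylarene in excess, and the symmetrical Z-homodimers are removed by chromatography.

## Retrosynthetic overview
- The Z-1,4-diarylbut-2-ene is disconnected at the C=C by Z-selective cross-metathesis of two allylarenes (7 and 12). A final MOM removal gives colpol.
- Ring A allylarene comes from hydroquinone by mono-methylation, allylation, Claisen rearrangement, MOM protection and bromination para to the allyl group.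
- Ring B allylarene comes from resorcinol by bis-MOM protection, C2 lithiation/bromination, Ir-catalysed C5 borylation and Suzuki allylation.
- No rings are formed; both arenes are carried in from hydroquinone and resorcinol. The only stereo-element is the Z-olefin, set in the coupling step.

## Route

**Step 1**
Reactants: 1 (hydroquinone)
Product: 2 (4-methoxyphenol)
Conditions: Me2SO4 (0.33 equiv relative to 1), aq. NaOH, H2O, 0 °C→rt
Reagents that add atoms: dimethyl sulfate, COS(=O)(=O)OC
Why: Excess hydroquinone gives statistical O-mono-methylation by Williamson alkylation, and the unreacted hydroquinone is washed out with water. There is no stereocenter.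

**Step 2**
Reactants: 2 (4-methoxyphenol); 3 (allyl bromide, C=CCBr)
Product: 4 (1-allyloxy-4-methoxybenzene)
Conditions: K2CO3, acetone, reflux
Reagents that add atoms: none (the allyl group comes from 3)
Why: Phenoxide O-alkylation (Williamson); it is clean because the only acidic OH is the phenol.

**Step 3**
Reactants: 4
Product: 5 (2-allyl-4-methoxyphenol)
Conditions: neat, 200 °C, sealed tube, N2
Reagents that add atoms: none
Why: Aromatic Claisen [3,3] rearrangement. The para position is blocked by OMe and the two ortho positions are equivalent, so a single regioisomer forms.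

**Step 4**
Reactants: 5
Product: 6 (2-allyl-4-methoxy-1-(methoxymethoxy)benzene)
Conditions: MOMCl, i-Pr2NEt, CH2Cl2, 0 °C→rt
Reagents that add atoms: chloromethyl methyl ether, COCCl
Why: Phenol O-alkylation gives an acid-labile MOM ether that survives metathesis. This also stops the free OH from directing bromination to the position ortho to it in the next step.

**Step 5**
Reactants: 6
Product: 7 (2-allyl-5-bromo-4-methoxy-1-(methoxymethoxy)benzene)
Conditions: NBS, MeCN, 0 °C→rt, dark
Reagents that add atoms: N-bromosuccinimide, O=C1CCC(=O)N1Br
Why: Electrophilic aromatic bromination goes to the position ortho to OMe and para to the alkyl group, as in 2,5-dialkoxyalkylbenzenes. The isolated terminal alkene is much less reactive than the electron-rich arene in polar MeCN.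

**Step 6**
Reactants: 8 (resorcinol)
Product: 9 (1,3-bis(methoxymethoxy)benzene)
Conditions: NaH, then MOMCl, THF/DMF, 0 °C→rt
Reagents that add atoms: chloromethyl methyl ether, COCCl
Why: Double phenoxide O-alkylation installs two MOM groups, which later act as ortho-directing groups.

**Step 7**
Reactants: 9
Product: 10 (2-bromo-1,3-bis(methoxymethoxy)benzene)
Conditions: n-BuLi, THF, 0 °C; then (BrCl2C)2, −78 °C→rt
Reagents that add atoms: 1,2-dibromotetrachloroethane, BrC(Cl)(Cl)C(Cl)(Cl)Br
Why: Directed ortho-metalation occurs at C2, the position between the two MOM-ether oxygens, where the lithium is chelated by both. The aryllithium is then brominated by the electrophilic Br source.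

**Step 8**
Reactants: 10
Product: 11 (2-[4-bromo-3,5-bis(methoxymethoxy)phenyl]-4,4,5,5-tetramethyl-1,3,2-dioxaborolane)
Conditions: B2pin2, [Ir(OMe)(cod)]2 (1.5 mol%), dtbpy (3 mol%), THF, 80 °C
Reagents that add atoms: bis(pinacolato)diboron, CC1(C)OB(OC1(C)C)B1OC(C)(C)C(C)(C)O1
Why: Ir-catalysed C–H borylation is sterically controlled. Only C5 is remote from all three substituents, so the Bpin goes para to Br, and the aryl C–Br bond is untouched.

**Step 9**
Reactants: 11; 3 (allyl bromide)
Product: 12 (5-allyl-2-bromo-1,3-bis(methoxymethoxy)benzene)
Conditions: Pd(PPh3)4 (5 mol%), Cs2CO3, THF/H2O, 65 °C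
Reagents that add atoms: none (the allyl group comes from 3)
Why: Suzuki–Miyaura sp2–sp3 coupling. Oxidative addition into allyl bromide is far faster than into the hindered, electron-rich 2,6-dialkoxyaryl bromide, so the Ar–Br survives.

**Step 10**
Reactants: 7 (1.0 equiv); 12 (2.5 equiv)
Product: 13 ((Z)-1-[5-bromo-4-methoxy-2-(MOMO)phenyl]-4-[4-bromo-3,5-bis(MOMO)phenyl]but-2-ene)
Conditions: Z-selective cyclometalated Ru catalyst (Ru nitrato-chelate type, 5 mol%), THF, 35 °C, N2 sweep to remove ethylene
Reagents that add atoms: none (ethylene is lost)
Why: Z-selective olefin cross-metathesis. The chelated Ru catalyst forces a syn metallacyclobutane, so the new C=C is formed kinetically as Z (>90:10). The excess partner 12 suppresses homodimerisation of 7, and the symmetrical homodimers are separated chromatographically.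

**Step 11**
Reactants: 13
Product: 14 (colpol)
Conditions: 3 M HCl, THF/MeOH (1:1), 40 °C
Reagents that add atoms: none
Why: Acid-catalysed acetal hydrolysis removes all three aryl MOM ethers. The aryl OMe, the Ar–Br bonds and the non-conjugated Z-olefin are stable to these conditions, so the Z geometry is retained.

## Compound list
1 | hydroquinone | Oc1ccc(O)cc1 | starting material
2 | 4-methoxyphenol | COc1ccc(O)cc1 | intermediate
3 | allyl bromide | C=CCBr | starting material
4 | 1-allyloxy-4-methoxybenzene | C=CCOc1ccc(OC)cc1 | intermediate
5 | 2-allyl-4-methoxyphenol | C=CCc1cc(OC)ccc1O | intermediate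
6 | 2-allyl-4-methoxy-1-(MOMO)benzene | C=CCc1cc(OC)ccc1OCOC | intermediate
7 | 2-allyl-5-bromo-4-methoxy-1-(MOMO)benzene | C=CCc1cc(OC)c(Br)cc1OCOC | intermediate
8 | resorcinol | Oc1cccc(O)c1 | starting material
9 | 1,3-bis(MOMO)benzene | COCOc1cccc(OCOC)c1 | intermediate
10 | 2-bromo-1,3-bis(MOMO)benzene | COCOc1cccc(OCOC)c1Br | intermediate
11 | 4-bromo-3,5-bis(MOMO)phenyl-Bpin | COCOc1cc(B2OC(C)(C)C(C)(C)O2)cc(OCOC)c1Br | intermediate
12 | 5-allyl-2-bromo-1,3-bis(MOMO)benzene | C=CCc1cc(OCOC)c(Br)c(OCOC)c1 | intermediate
13 | tris-MOM (Z)-diarylbutene | COc1cc(C/C=C\Cc2cc(OCOC)c(Br)c(OCOC)c2)c(OCOC)cc1Br | intermediate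
14 | colpol | COc1cc(C/C=C\Cc2cc(O)c(Br)c(O)c2)c(O)cc1Br | target

**Total steps:** 11
**Longest linear sequence:** 7 (1→2→4→5→6→7→13→14, i.e. steps 1–5, 10, 11)

## Three steps most likely to fail
1. **Step 10 (Z-selective cross-metathesis):** it gives a statistical product mix, and Ru-H isomerisation of the allylarenes to propenylarenes is a risk. Fallback: a Z-selective Wittig reaction. Ozonolysis of 7 gives the arylacetaldehyde, which is coupled with the non-stabilised ylide from the ring-B 2-arylethyl phosphonium salt (NaHMDS, THF, −78 °C).
2. **Step 5 (regioselective bromination of 6):** bromination at the position ortho to OMOM, or addition to the alkene, would erode the yield. Fallback: bring Br in before the allyl group. Dakin oxidation of 3-bromo-4-methoxybenzaldehyde gives 3-bromo-4-methoxyphenol, and allylation then Claisen rearrangement occurs at the unhindered position para to Br, giving the same ring-A allylarene pattern after MOM protection.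
3. **Step 9 (chemoselective Suzuki allylation with Ar–Br present):** oligomerisation or Ar–Br coupling would compete. Fallback: reverse the order. Ir-borylate 9, allylate to 1-allyl-3,5-bis(MOMO)benzene, then do the C2 lithiation/bromination as the last ring-B step.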